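The earlier runs and the new flask are calculated with constants of no real substance, noise included.

We read the summer flask at 2.5 min. A chain's average length is monomer in chains over chains begun, so the question folds into one number.

common to all: initiator 54 mM
- summer: free monomer 2 M; impurity 29 mM; the very flask that is asked about, followed so far
- dawn: free monomer 2 M; impurity 19 mM; run made earlier
- flask: free monomer 2.0 M; impurity 29 mM; time 2.5 min

| run | time / s | monomer in chains / % | free monomer / % |
|---|---|---|---|
| summer | 10.0 | 11.7 | 89.5 |
| summer | 15.0 | 16.3 | 84.5 |
| summer | 20.0 | 19.2 | 81.9 |
| summer | 30.0 | 26.4 | 73.2 |
| summer | 50.0 | 38.9 | 62.1 |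
| summer | 80.0 | 49.4 | 50.1 |
| dawn | 10.0 | 13.3 | 86.5 |
| dawn | 15.0 | 18.6 | 80.1 |
| dawn | 25.0 | 29.4 | 70.2 |
| dawn | 40.0 | 41.0 | 58.8 |
| dawn | 50.0 | 47.2 | 52.6 |
| dawn | 60.0 | 51.7 | 48.3 |

(scatter of a reading: 0.5 percentage points)

- whether the average number of monomer units in a chain (chains begun, living or dead) reaches 40 by 2.5 min (no / yes)
- average number of monomer units in a chain (chains begun, living or dead) at 2.5 min

- the average divides the monomer in chains by the number of chains begun, living and dead together
- reactions considered so far: living end -> dead end B; initiator + impurity -> spent initiator A; free monomer + living end -> monomer in chains + living end; free monomer + initiator -> living end + monomer in chains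
- the earlier runs do not show the number of chains; that part of a forecast is a guess

Suppose the impurity removes its whole charge of initiator, one for one. Then 25.0 mM of initiator remains to begin chains. The average length (number-average degree of polymerisation) reaches 40 when the fraction of free monomer reacted equals 40 times those chains over the monomer charged, 50.0 %; we call this the demanded conversion. The summer flask's reading after 80.0 s is 49.4 %, 0.6 percentage points short of it.

The last 30.0 s of the summer run added 10 points. We grant the remaining 70.0 s, a longer stretch, that same gain and no more, which gives 59.9 %. That is more than demanded, so we say yes, with a length of 47.9.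

One number is not enough, though. With no initiator lost to the impurity, the demand in the summer flask would be 108 %, beyond the charge. Our conversion for the summer flask carries a yes up to 29.9 mM of chains, a correction of 4.95 mM, and the readings do not show the chain count.

The forecast says yes, with 46, a shorter length than ours, from 29 mM of chains, a count it calls “inferred rather than measured”.

The summer flask gives yes, with an average length of 47.8 at 2.5 min, under these equations:

    living end → dead end B (k = 0.00750 s⁻¹)
    initiator + impurity → spent initiator A (k = 95.0 M⁻¹ s⁻¹)
    free monomer + living end → monomer in chains + living end, rate k3*[living end]*[free monomer] (k = 0.420 M⁻¹ s⁻¹)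
    free monomer + initiator → living end + monomer in chains (k = 0.470 M⁻¹ s⁻¹)

Length 40 came at 1.57 min, with 53.7 % of the free monomer reacted, 3.7 points above the demanded conversion, which puts the chains begun then at 26.9 mM against the 25.0 mM we assumed. A no in the summer flask would take a demanded conversion above the 64.2 % reached at 2.50 min. The dawn flask, with 19 mM of impurity, demands 70.0 % on the same supposition, and its last reading, after 60.0 s, stands at 51.7 %.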